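all flasks: solid substrate 0.40 M
- birch: reagent 0.29 M; run made earlier
- elm: reagent 1.9 M; run made earlier
- dawn: reagent 0.200 M; time 6.0 min
- winter: reagent 1.60 M; time 6.0 min

| run | time / min | first product / % | solid substrate / % |
|---|---|---|---|
| birch | 0.833 | 5.9 | 86.8 |
| birch | 1.50 | 9.4 | 79.4 |
| birch | 2.50 | 13.6 | 70.3 |
| birch | 3.00 | 15.8 | 66.5 |
| birch | 4.00 | 16.9 | 61.5 |
| birch | 5.00 | 18.2 | 56.9 |
| birch | 6.00 | 20.4 | 53.7 |
| elm | 0.833 | 5.4 | 80.8 |
| elm | 1.50 | 6.5 | 67.2 |
| elm | 2.50 | 7.2 | 46.0 |
| elm | 3.00 | 7.2 | 35.5 |
| elm | 4.00 | 9.1 | 16.3 |
| elm | 5.00 | 9.2 | 0 |
| elm | 6.00 | 2.6 | 0 |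

(readings scatter by 0.5 percentage points)

- solid, in amounts per volume of the solution: solid substrate
- at the start none of the solid substrate is in solution

1. which of these holds the largest part of the solid substrate at the end of dawn (first product / tris adduct / solid substrate / bis adduct)
2. which of these holds the largest part of the solid substrate at the end of winter (first product / tris adduct / solid substrate / bis adduct)
3. first product at the end of winter, in percent of the solid substrate charged

- The one constant I could find was a slope: in elm the solid fell straight from 67.2% to 16.3%, a fraction 0.204 min⁻¹ of its charge. I assumed the same crawl in winter, which clears the solid after 4.91 min, earlier than the reading.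
- Dawn's reagent covers half its substrate, so I expected solid substrate to stay largest there, and tris adduct to lead in winter.
- With elm's solid gone, first product fell from 9.2% to 2.6%. A tris adduct holds 3 reagents, so I put elm's mean free reagent at its floor, 0.700 M. That gave the wastage constant, the pseudo-first-order loss of first product per molar of free reagent: 1.81 M⁻¹ min⁻¹. Replacing the curve by that mean costs about 10.5%, from the reagent that first product could still claim.
- From below, winter has less reagent than elm, so I expected it to end above elm's 2.6%.
- Tighter, I took first product at clearing as crawl over wastage, then let it decay at winter's floor, 0.400 M. Reagent averaged over the run, 1.00 M, gives the low end, 5.14%. Reagent a minute before clearing, 0.644 M, gives the high end, 7.98%.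
- The forecast gave solid substrate for dawn, tris adduct for winter and 5.5%, with first product that “then decays at about 0.9/min”, a figure inside my bracket.

    reagent + bis adduct → tris adduct (k = 0.541 M⁻¹ s⁻¹)
    solid substrate ⇌ starting material, rate k2*(cs2 - [starting material]) while solid is left; crystals form when [starting material] > cs2 (solubility = 47.0 mM, k = 0.0373 s⁻¹)
    reagent + first product → bis adduct (k = 0.0339 M⁻¹ s⁻¹)
    starting material + reagent → first product (k = 0.101 M⁻¹ s⁻¹)
    reagent → decomposition product (k = 4.82 × 10⁻⁵ s⁻¹)

- Winter read 7.73% of first product, inside the bracket, with 91.4% tris adduct, while dawn kept 62.1% solid substrate. Winter's free reagent at 6.00 min was 0.451 M, so the wastage constant gave first product a half-life of 0.851 min. The same winter flask, left until 25 min, ran 22.3 such half-lives further, and its first product stood at 0%.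

Readings and results are calculated from invented constants; noise was put on by code.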